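A small charge of E feeds two takers, so this flask is reckoned as a ledger of E.

| flask | G | E | remark | time |
|---|---|---|---|---|
| summer | 2.0 × 10⁻⁴ M | 0.20 mM | run made earlier |  |
| midnight | 2.0 × 10⁻⁴ M | 0.45 mM | run made earlier |  |
| dawn | 4.0 × 10⁻⁴ M | 0.30 mM | run made earlier |  |
| flask | 2.0 × 10⁻⁴ M | 0.300 mM |  | 12 min |

| run | time / min | L / % |
|---|---|---|
| summer | 2.00 | 23.3 |
| summer | 4.00 | 31.1 |
| summer | 6.00 | 30.6 |
| summer | 8.00 | 31.8 |
| summer | 10.0 | 31.9 |
| summer | 12.0 | 30.2 |
| midnight | 1.00 | 20.2 |
| midnight | 1.50 | 28.5 |
| midnight | 2.50 | 42.8 |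
| midnight | 4.00 | 56.0 |
| midnight | 8.00 | 59.0 |
| midnight | 12.0 | 58.3 |
| dawn | 2.50 | 18.4 |
| dawn | 5.00 | 19.7 |
| dawn | 8.00 | 20.0 |
| dawn | 10.0 | 22.2 |
| dawn | 12.0 | 22.2 |

(readings scatter by 1 percentage point)

- how much L there is at 12 min, in percent of the G charged
- the change that raises the amount of L at 12 min, in percent of the G charged most ("none" if none brings more than 2 percentage points) (Friday's / Sunday's / Monday's / none)
- amount of L at 12 min, in percent of the G charged, after Friday's

- Friday's: doubling the amount of E, all else as stated
- Sunday's: doubling the solubility of G, all else as stated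
- Monday's: doubling the dissolution coefficient of G, all else as stated

In the summer run L levels off near 31.1% of the G charged, with 68.9% of the G not in L. So the reckoning takes E, not G, as the limiting reagent. The ledger has few entries: E goes to L through Z, or to Q, while X is a store that can return E.

The E share is the fraction of the E charged that ends in L, read as plateau L times G charged over E charged. The dawn run holds the flask's E charge and gives 0.286, the E share, which leaves 0.714 for Q. The summer run reads 0.311 and the midnight run 0.261, and the dawn run, with twice their G, sits between them. The flask should therefore reach 42.9% of L.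

Friday's charge, following the slide of the share with E, has a share of 0.230 and gives 69.1%. Sunday's, with the odds of L against Q doubled at best, gives 66.8%, less than Friday's by 2.3 percentage points. Monday's quickens dissolving without raising its ceiling, so it is placed below Sunday's, and the choice is Friday's.

The forecast says 43% (40.5% to 45.5%), Friday's and 70% (63% to 76%), slightly above the 69.1% reckoned here: “Friday narrowly wins.”

The flask gives 43.0% of L, an E share of 0.287, with 0% of E left and Q holding 0.713 of the E charged. Friday's wins, reaching 70.0% with a gain of 27 points, against 20 points for Sunday's and 12 points for Monday's.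

    E → Q (k = 0.0130 s⁻¹)
    G → J (k = 7.60 × 10⁻⁵ s⁻¹)
    Z + E → L (k = 220 M⁻¹ s⁻¹)
    G ⇌ Z, rate k4*(cs4 - [Z]) while solid is left; crystals form when [Z] > cs4 (solubility = 0.0690 mM, k = 0.0170 s⁻¹)
    E ⇌ X (K = 0.410, k = 0.570 s⁻¹)

A neighbouring flask charges 7.5 × 10⁻⁵ M of E, 0.375 equiv to G. The carried share promises 10.7% of L there, and that flask gives 13.0%, so its share is 0.347, higher than the flask's. Its Q takes 0.653 of the E charged, and 0% of E is left.

All runs were generated by integration for substances that don't exist; the scatter is artificial.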